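**Retrosynthetic overview**

1. The strategy rests on the C3(=O)–C4(CH3)=C5–C6H2 unit that spans ring A (cyclopentenone, C1–C5) and ring B (cycloheptane, C1, C5–C10). It is the hydrolysis product of a 3-silyloxy-3,5-diene (C3=C4–C5=C6), so the target is traced back (ester removal, enol-ether and acetonide hydrolysis) to the tricyclic silyl dienol ether 27.
2. 27 is opened at C5=C6 and C3=C4 to the acyclic dienyne 26 (C6 vinyl, C4≡C5 propyne, C3 silyl enol ether). One ruthenium cascade closes ring B first (enyne step) and ring A second (enol-ether step).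
3. 26 comes from keto diol 23 (acetonide across O8/O11, kinetic enol silylation). C11 and O8 are cis on ring B, which corresponds to a syn aldol, so C7–C8 is made by an auxiliary-controlled syn aldol of crotonyl imide 18 with aldehyde 14; the C11 methyl groups come from methyl addition to the ester.
4. Aldehyde 14 comes from (S)-4-methyl-δ-valerolactone 3 (C10 from the chiral pool). Trans alkylation sets C1, the lactone carbonyl becomes the propyne and the methallyl group the masked C3 ketone.

Key step: step 15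

Assumption: carbons are numbered as in the guaianes (C1 ring-fusion CH, C2 H2, C3 ketone, C4 bearing CH3, C5 ring-fusion alkene carbon, C6 H2, C7 bearing C11, C8 bearing the isobutyrate, C9 H2, C10 bearing CH3), and methyl hydrogen (R)-3-methylglutarate is taken to be available in high enantiomeric purity.

**Route**

Step 1
Reactants: 1 methyl hydrogen (R)-3-methylpentanedioate
Product: 3 (S)-4-methyloxan-2-one, via sodium (S)-5-hydroxy-3-methylpentanoate 2 (not isolated)
Conditions: NaH (1.0 equiv), THF, 0 °C; LiBH4, 0 °C → rt; then 3 M HCl, rt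
Reagents that add atoms: none
Why: Chemoselective borohydride reduction of the ester beside the inert carboxylate salt, then acid-promoted lactonisation, should give the δ-lactone with the C10 centre untouched (the descriptor changes from R to S only because the substituent priorities change).

Step 2
Reactants: 3 (S)-4-methyloxan-2-one; 4 3-bromo-2-methylprop-1-ene
Product: 6 (3R,4S)-4-methyl-3-(2-methylprop-2-enyl)oxan-2-one, via lithium lactone enolate 5 (not isolated)
Conditions: LiN(i-Pr)2, THF, −78 °C; then 4, DMPU, −78 → −40 °C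
Reagents that add atoms: none
Why: Lactone enolate alkylation, in which the allylic bromide should enter the half-chair enolate on the face opposite the neighbouring C10 methyl group, setting C1 (R) trans to C10.

Step 3
Reactants: 6 (3R,4S)-4-methyl-3-(2-methylprop-2-enyl)oxan-2-one
Product: 8 (3R,4S)-4-methyl-3-(2-oxopropyl)oxan-2-one, via secondary ozonide 7 (not isolated)
Conditions: O3, CH2Cl2, −78 °C; then PPh3, −78 °C → rt
Reagents that add atoms: ozone, [O-][O+]=O
Why: Ozonolysis with reductive work-up cleaves the only C=C bond and leaves the methyl ketone that is the C3 carbonyl with its sacrificial methyl group.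

Step 4
Reactants: 8 (3R,4S)-4-methyl-3-(2-oxopropyl)oxan-2-one
Product: 9 (3R,4S)-4-methyl-3-[(2-methyl-1,3-dioxolan-2-yl)methyl]oxan-2-one
Conditions: Me3SiOCH2CH2OSiMe3, Me3SiOTf (cat.), CH2Cl2, −78 → −20 °C
Reagents that add atoms: 1,2-bis(trimethylsilyloxy)ethane, C[Si](C)(C)OCCO[Si](C)(C)C
Why: Noyori ketalisation under aprotic, low-temperature conditions should protect the ketone without opening the lactone.

Step 5
Reactants: 9 (3R,4S)-4-methyl-3-[(2-methyl-1,3-dioxolan-2-yl)methyl]oxan-2-one
Product: 10 (3R,4S)-4-methyl-3-[(2-methyl-1,3-dioxolan-2-yl)methyl]oxan-2-ol (both anomers)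
Conditions: i-Bu2AlH (1.1 equiv), CH2Cl2, −78 °C; aqueous potassium sodium tartrate
Reagents that add atoms: none
Why: Partial hydride reduction of a lactone to the lactol, the tetrahedral aluminate being stable at −78 °C until work-up.

Step 6
Reactants: 10 (3R,4S)-4-methyl-3-[(2-methyl-1,3-dioxolan-2-yl)methyl]oxan-2-ol
Product: 11 (3S,4R)-3-methyl-4-[(2-methyl-1,3-dioxolan-2-yl)methyl]hex-5-yn-1-ol
Conditions: dimethyl (1-diazo-2-oxopropyl)phosphonate, K2CO3, MeOH, 0 °C → rt
Reagents that add atoms: dimethyl (1-diazo-2-oxopropyl)phosphonate, COP(=O)(OC)C(=[N+]=[N-])C(C)=O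
Why: Seyferth–Gilbert homologation in the Ohira–Bestmann variant acts on the open hydroxy-aldehyde tautomer of the lactol, turning the C5 carbonyl into the terminal C5≡C4 alkyne and freeing the C8 hydroxyl.

Step 7
Reactants: 11 (3S,4R)-3-methyl-4-[(2-methyl-1,3-dioxolan-2-yl)methyl]hex-5-yn-1-ol
Product: 13 (3S,4R)-3-methyl-4-[(2-methyl-1,3-dioxolan-2-yl)methyl]hept-5-yn-1-ol, via dilithio alkoxide alkynide 12 (not isolated)
Conditions: n-BuLi (2.2 equiv), THF, −78 → −20 °C; MeI (1.1 equiv), DMPU, −78 → 0 °C
Reagents that add atoms: iodomethane, CI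
Why: Alkynide alkylation of the dianion, the lithium alkoxide being far less nucleophilic towards iodomethane than the alkynide carbon, so methylation should occur at C4.

Step 8
Reactants: 13 (3S,4R)-3-methyl-4-[(2-methyl-1,3-dioxolan-2-yl)methyl]hept-5-yn-1-ol
Product: 14 (3S,4R)-3-methyl-4-[(2-methyl-1,3-dioxolan-2-yl)methyl]hept-5-ynal
Conditions: Dess–Martin periodinane, pyridine, CH2Cl2, 0 °C → rt
Reagents that add atoms: none
Why: Dess–Martin oxidation of the primary alcohol to the C8 aldehyde, buffered with pyridine to spare the dioxolane; the aldehyde has no α-stereocentre to lose.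

Step 9
Reactants: 15 (S)-4-benzyloxazolidin-2-one; 16 (E)-but-2-enoyl chloride
Product: 18 (S)-4-benzyl-3-[(E)-but-2-enoyl]oxazolidin-2-one, via N-lithio oxazolidinone 17 (not isolated)
Conditions: n-BuLi, THF, −78 °C; then 16, −78 → 0 °C
Reagents that add atoms: none
Why: N-Acylation of the lithiated oxazolidinone with the acid chloride.

Step 10
Reactants: 18 (S)-4-benzyl-3-[(E)-but-2-enoyl]oxazolidin-2-one; 14 (3S,4R)-3-methyl-4-[(2-methyl-1,3-dioxolan-2-yl)methyl]hept-5-ynal
Product: 20 (S)-4-benzyl-3-[(2S,3R,5S,6R)-2-ethenyl-3-hydroxy-5-methyl-6-[(2-methyl-1,3-dioxolan-2-yl)methyl]non-7-ynoyl]oxazolidin-2-one, via dibutylboron dienolate 19 (not isolated)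
Conditions: Bu2BOTf, Et3N, CH2Cl2, −78 → 0 °C; then 14, −78 → 0 °C; pH 7 buffer, MeOH, 30% H2O2, 0 °C
Reagents that add atoms: none
Why: Evans syn aldol of the (Z)-boron dienolate formed by γ-deprotonation of the crotonyl imide, which should react at its α-carbon through a closed chair transition state on the face away from the benzyl group, setting C7 (S) and C8 (R) under auxiliary control whatever the remote C10 centre.

Step 11
Reactants: 20 (S)-4-benzyl-3-[(2S,3R,5S,6R)-2-ethenyl-3-hydroxy-5-methyl-6-[(2-methyl-1,3-dioxolan-2-yl)methyl]non-7-ynoyl]oxazolidin-2-one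
Product: 21 methyl (2S,3R,5S,6R)-2-ethenyl-3-hydroxy-5-methyl-6-[(2-methyl-1,3-dioxolan-2-yl)methyl]non-7-ynoate
Conditions: MeMgBr (1.5 equiv) added to MeOH, then 20, CH2Cl2/MeOH, 0 °C
Reagents that add atoms: methanol, CO
Why: Transesterification with bromomagnesium methoxide, a weakly basic nucleophile that should cleave the exocyclic imide carbonyl without epimerising or conjugating the α-vinyl centre.

Step 12
Reactants: 21 methyl (2S,3R,5S,6R)-2-ethenyl-3-hydroxy-5-methyl-6-[(2-methyl-1,3-dioxolan-2-yl)methyl]non-7-ynoate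
Product: 23 (4R,5S,7R,8S)-8-ethenyl-7,9-dihydroxy-5,9-dimethyl-4-(prop-1-ynyl)decan-2-one, via ketal diol 22 (not isolated)
Conditions: MeLi, CeCl3 (6 equiv each), THF, −78 → −40 °C; then 1 M HCl, THF, rt
Reagents that add atoms: methyllithium, [Li]C; water, O
Why: Double addition of the weakly basic organocerium reagent to the ester should give the C11 carbinol without enolising the doubly activated C7–H, and the acidic quench hydrolyses the dioxolane to free the C3 ketone.

Step 13
Reactants: 23 (4R,5S,7R,8S)-8-ethenyl-7,9-dihydroxy-5,9-dimethyl-4-(prop-1-ynyl)decan-2-one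
Product: 24 (4R,5S)-6-[(4R,5S)-5-ethenyl-2,2,6,6-tetramethyl-1,3-dioxan-4-yl]-5-methyl-4-(prop-1-ynyl)hexan-2-one
Conditions: 2-methoxypropene, PPTS (cat.), CH2Cl2, 0 °C → rt
Reagents that add atoms: 2-methoxypropene, C=C(C)OC
Why: Acid-catalysed acetal exchange should tie the secondary C8 and tertiary C11 hydroxyls into a six-membered acetonide in which the C6 vinyl group and the C9 chain are cis, the ketone being inert under these conditions.

Step 14
Reactants: 24 (4R,5S)-6-[(4R,5S)-5-ethenyl-2,2,6,6-tetramethyl-1,3-dioxan-4-yl]-5-methyl-4-(prop-1-ynyl)hexan-2-one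
Product: 26 tert-butyl-[(4R,5S)-6-[(4R,5S)-5-ethenyl-2,2,6,6-tetramethyl-1,3-dioxan-4-yl]-5-methyl-4-(prop-1-ynyl)hex-1-en-2-yl]oxy-dimethylsilane, via potassium enolate 25 (not isolated)
Conditions: KN(SiMe3)2, THF, −78 °C; t-BuMe2SiCl, −78 → −40 °C; Et3N, cold aqueous NaHCO3 work-up
Reagents that add atoms: tert-butyldimethylsilyl chloride, CC(C)(C)[Si](C)(C)Cl
Why: Kinetic deprotonation of the methyl ketone at the unhindered methyl group by a bulky amide base, then O-silylation, should give the terminal silyl enol ether, the C2 methylene being shielded by the branched C1.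

Step 15
Reactants: 26 tert-butyl-[(4R,5S)-6-[(4R,5S)-5-ethenyl-2,2,6,6-tetramethyl-1,3-dioxan-4-yl]-5-methyl-4-(prop-1-ynyl)hex-1-en-2-yl]oxy-dimethylsilane
Product: 27 tricyclic silyl dienol ether: (1R,7S,8R,10S)-3-(tert-butyldimethylsilyloxy)guaia-3,5-diene-8,11-diol 8,11-acetonide
Conditions: second-generation Grubbs catalyst RuCl2(=CHPh)(PCy3)(H2IMes) (10 mol %, two portions), 1,4-benzoquinone (10 mol %), degassed toluene (0.003 M), 80 °C, argon sparge
Reagents that add atoms: none
Why: Proposed new method: the ruthenium benzylidene should exchange at the only monosubstituted alkene (C6 vinyl) to give the C6 alkylidene, which adds across the C4≡C5 alkyne in the exo sense (C6 to C5, ruthenium to C4) and after opening of the ruthenacyclobutene leaves ring B as a cycloheptene (C5=C6) with a methyl-substituted vinyl alkylidene on C4; this alkylidene then undergoes ring-closing metathesis with the 2-silyloxy-1-alkene (C3=CH2), forming C3=C4, closing ring A and releasing the ruthenium methylidene, which carries the chain with loss of ethene. The closest known reaction types are tandem ring-closing dienyne metathesis to fused bicyclic 1,3-dienes and ring-closing metathesis of acyclic silyl enol ethers; their union, with a tetrasubstituted enol-ether terminus after a seven-membered enyne closure, has no direct precedent. Ring B closes by exo-mode enyne metathesis to a seven-membered ring and ring A by five-membered ring-closing metathesis between a disubstituted alkylidene and a 1,1-disubstituted enol ether. No stereocentre is formed, and C1, C7, C8 and C10 are spectators under the neutral conditions. The step needs initiation at C6 and exo regiochemistry: the enol ether is 1,1-disubstituted and electron-rich and so loads slowly, an exo closure from its end would require a four-membered ring, and the cis-5,6-disubstituted dioxane holds the C6 vinyl group and the C9 chain gauche, which brings the alkylidene near the alkyne. High dilution, heat and removal of ethene are used so that the second, hindered closure can compete with capture of the C4 alkylidene by ethene or by another molecule.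

Step 16
Reactants: 27 tricyclic silyl dienol ether
Product: 29 (5S,6R,8S,8aR)-6-hydroxy-5-(2-hydroxypropan-2-yl)-3,8-dimethyl-4,5,6,7,8,8a-hexahydroazulen-2(1H)-one, via enone acetonide 28 (not isolated)
Conditions: 1 M HCl, THF, 0 °C → rt
Reagents that add atoms: none
Why: Acid hydrolysis, in which C-protonation of the silyl dienol ether (at C6, or at C4 followed by acid-catalysed conjugation) should give the thermodynamically preferred tetrasubstituted C4=C5 enone and the same acid removes the strained acetonide, the mild non-basic conditions leaving C1 untouched.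

Step 17
Reactants: 29 (5S,6R,8S,8aR)-6-hydroxy-5-(2-hydroxypropan-2-yl)-3,8-dimethyl-4,5,6,7,8,8a-hexahydroazulen-2(1H)-one
Product: 30 (5S,6R,8S,8aR)-5-(2-hydroxypropan-2-yl)-3,8-dimethyl-2-oxo-1,2,4,5,6,7,8,8a-octahydroazulen-6-yl 2-methylpropanoate
Conditions: i-PrCOCl (1.2 equiv), pyridine, DMAP (cat.), CH2Cl2, 0 °C
Reagents that add atoms: 2-methylpropanoyl chloride, CC(C)C(Cl)=O
Why: Selective O-acylation of the secondary C8 hydroxyl, the tertiary C11 hydroxyl being unreactive towards the acid chloride under these conditions.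

Step 18
Reactants: 30 (5S,6R,8S,8aR)-5-(2-hydroxypropan-2-yl)-3,8-dimethyl-2-oxo-1,2,4,5,6,7,8,8a-octahydroazulen-6-yl 2-methylpropanoate
Product: 31 (5S,6R,8S,8aR)-5-(2-acetoxypropan-2-yl)-3,8-dimethyl-2-oxo-1,2,4,5,6,7,8,8a-octahydroazulen-6-yl 2-methylpropanoate (target)
Conditions: Ac2O, DMAP (1 equiv), Et3N, CH2Cl2, rt → 40 °C
Reagents that add atoms: acetic anhydride, CC(=O)OC(C)=O
Why: DMAP-mediated (Steglich-type) acetylation through the N-acetylpyridinium ion, which should acylate the tertiary C11 alcohol without acid that could ionise it.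

**Compound list**

1 | methyl hydrogen (R)-3-methylpentanedioate | COC(=O)C[C@H](C)CC(=O)O | starting material
2 | sodium (S)-5-hydroxy-3-methylpentanoate | [Na+].[O-]C(=O)C[C@@H](C)CCO | intermediate (not isolated)
3 | (S)-4-methyloxan-2-one | O=C1C[C@@H](C)CCO1 | intermediate
4 | 3-bromo-2-methylprop-1-ene | C=C(C)CBr | starting material
5 | lithium (4S)-4-methyl-3,4-dihydro-2H-pyran-6-olate (lactone enolate) | [Li]OC1=C[C@@H](C)CCO1 | intermediate (not isolated)
6 | (3R,4S)-4-methyl-3-(2-methylprop-2-enyl)oxan-2-one | O=C1[C@H](CC(C)=C)[C@@H](C)CCO1 | intermediate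
7 | (3R,4S)-4-methyl-3-[(3-methyl-1,2,4-trioxolan-3-yl)methyl]oxan-2-one (secondary ozonide, trioxolane carbon epimers) | O=C1[C@H](CC2(C)OCOO2)[C@@H](C)CCO1 | intermediate (not isolated)
8 | (3R,4S)-4-methyl-3-(2-oxopropyl)oxan-2-one | O=C1[C@H](CC(C)=O)[C@@H](C)CCO1 | intermediate
9 | (3R,4S)-4-methyl-3-[(2-methyl-1,3-dioxolan-2-yl)methyl]oxan-2-one | O=C1[C@H](CC2(C)OCCO2)[C@@H](C)CCO1 | intermediate
10 | (3R,4S)-4-methyl-3-[(2-methyl-1,3-dioxolan-2-yl)methyl]oxan-2-ol (both anomers) | OC1[C@H](CC2(C)OCCO2)[C@@H](C)CCO1 | intermediate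
11 | (3S,4R)-3-methyl-4-[(2-methyl-1,3-dioxolan-2-yl)methyl]hex-5-yn-1-ol | OCC[C@H](C)[C@@H](CC1(C)OCCO1)C#C | intermediate
12 | dilithio alkoxide alkynide of 11 | [Li]OCC[C@H](C)[C@@H](CC1(C)OCCO1)C#C[Li] | intermediate (not isolated)
13 | (3S,4R)-3-methyl-4-[(2-methyl-1,3-dioxolan-2-yl)methyl]hept-5-yn-1-ol | OCC[C@H](C)[C@@H](CC1(C)OCCO1)C#CC | intermediate
14 | (3S,4R)-3-methyl-4-[(2-methyl-1,3-dioxolan-2-yl)methyl]hept-5-ynal | O=CC[C@H](C)[C@@H](CC1(C)OCCO1)C#CC | intermediate
15 | (S)-4-benzyloxazolidin-2-one | O=C1N[C@@H](Cc2ccccc2)CO1 | starting material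
16 | (E)-but-2-enoyl chloride | C/C=C/C(Cl)=O | starting material
17 | N-lithio (S)-4-benzyloxazolidin-2-one | [Li]N1[C@@H](Cc2ccccc2)COC1=O | intermediate (not isolated)
18 | (S)-4-benzyl-3-[(E)-but-2-enoyl]oxazolidin-2-one | C/C=C/C(=O)N1[C@@H](Cc2ccccc2)COC1=O | intermediate
19 | (Z)-dibutylboron dienolate of 18 | C=C/C=C(\OB(CCCC)CCCC)N1[C@@H](Cc2ccccc2)COC1=O | intermediate (not isolated)
20 | (S)-4-benzyl-3-[(2S,3R,5S,6R)-2-ethenyl-3-hydroxy-5-methyl-6-[(2-methyl-1,3-dioxolan-2-yl)methyl]non-7-ynoyl]oxazolidin-2-one | O=C(N1[C@@H](Cc2ccccc2)COC1=O)[C@@H](C=C)[C@H](O)C[C@H](C)[C@@H](CC3(C)OCCO3)C#CC | intermediate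
21 | methyl (2S,3R,5S,6R)-2-ethenyl-3-hydroxy-5-methyl-6-[(2-methyl-1,3-dioxolan-2-yl)methyl]non-7-ynoate | COC(=O)[C@@H](C=C)[C@H](O)C[C@H](C)[C@@H](CC1(C)OCCO1)C#CC | intermediate
22 | (3S,4R,6S,7R)-3-ethenyl-2,6-dimethyl-7-[(2-methyl-1,3-dioxolan-2-yl)methyl]dec-8-yne-2,4-diol (ketal diol) | C=C[C@H](C(C)(C)O)[C@H](O)C[C@H](C)[C@@H](CC1(C)OCCO1)C#CC | intermediate (not isolated)
23 | (4R,5S,7R,8S)-8-ethenyl-7,9-dihydroxy-5,9-dimethyl-4-(prop-1-ynyl)decan-2-one | C=C[C@H](C(C)(C)O)[C@H](O)C[C@H](C)[C@@H](CC(C)=O)C#CC | intermediate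
24 | (4R,5S)-6-[(4R,5S)-5-ethenyl-2,2,6,6-tetramethyl-1,3-dioxan-4-yl]-5-methyl-4-(prop-1-ynyl)hexan-2-one | C=C[C@@H]1C(C)(C)OC(C)(C)O[C@@H]1C[C@H](C)[C@@H](CC(C)=O)C#CC | intermediate
25 | potassium enolate of 24 (terminal) | C=C[C@@H]1C(C)(C)OC(C)(C)O[C@@H]1C[C@H](C)[C@@H](CC(=C)O[K])C#CC | intermediate (not isolated)
26 | tert-butyl-[(4R,5S)-6-[(4R,5S)-5-ethenyl-2,2,6,6-tetramethyl-1,3-dioxan-4-yl]-5-methyl-4-(prop-1-ynyl)hex-1-en-2-yl]oxy-dimethylsilane (dienyne precursor) | C=C[C@@H]1C(C)(C)OC(C)(C)O[C@@H]1C[C@H](C)[C@@H](CC(=C)O[Si](C)(C)C(C)(C)C)C#CC | intermediate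
27 | (1R,7S,8R,10S)-3-(tert-butyldimethylsilyloxy)guaia-3,5-diene-8,11-diol 8,11-acetonide (ring A cyclopentadiene C3=C4, ring B C5=C6, cis-fused tetramethyl-1,3-dioxane across C7/C8) | CC1=C(O[Si](C)(C)C(C)(C)C)C[C@H]2C1=C[C@@H]3C(C)(C)OC(C)(C)O[C@@H]3C[C@@H]2C | intermediate
28 | (1R,7S,8R,10S)-8,11-dihydroxyguai-4-en-3-one 8,11-acetonide | CC1(C)OC(C)(C)[C@H]2CC3=C(C)C(=O)C[C@@H]3[C@@H](C)C[C@H]2O1 | intermediate (not isolated)
29 | (5S,6R,8S,8aR)-6-hydroxy-5-(2-hydroxypropan-2-yl)-3,8-dimethyl-4,5,6,7,8,8a-hexahydroazulen-2(1H)-one | CC(C)(O)[C@H]1CC2=C(C)C(=O)C[C@@H]2[C@@H](C)C[C@H]1O | intermediate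
30 | (5S,6R,8S,8aR)-5-(2-hydroxypropan-2-yl)-3,8-dimethyl-2-oxo-1,2,4,5,6,7,8,8a-octahydroazulen-6-yl 2-methylpropanoate | CC(C)(O)[C@H]1CC2=C(C)C(=O)C[C@@H]2[C@@H](C)C[C@H]1OC(=O)C(C)C | intermediate
31 | (5S,6R,8S,8aR)-5-(2-acetoxypropan-2-yl)-3,8-dimethyl-2-oxo-1,2,4,5,6,7,8,8a-octahydroazulen-6-yl 2-methylpropanoate | CC(=O)OC(C)(C)[C@H]1CC2=C(C)C(=O)C[C@@H]2[C@@H](C)C[C@H]1OC(=O)C(C)C | target

**Step count**

Total steps: 18. Longest linear sequence: 17 (steps 1–8 and 10–18; step 9 prepares the aldol partner).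

**Steps most likely to fail**

1. Step 15 (Proposed new method). After ring B has closed, the C4 alkylidene may fail to engage the hindered, electron-rich enol ether to form the tetrasubstituted C3=C4 bond. It would then be quenched by ethene or by a second molecule, or the catalyst would be drained as an unreactive siloxy-substituted carbene. The fallback uses known chemistry, sets out from 26 and comes back at 27. Ring B is closed alone by ring-closing enyne metathesis with the first-generation Grubbs catalyst RuCl2(=CHPh)(PCy3)2 under ethene (1 atm, CH2Cl2, rt), which leaves the enol ether alone and should give the isopropenyl cycloheptene triene F1. Ring A is then closed in a separate operation by ring-closing metathesis of the isopropenyl group with the silyl enol ether, using the Schrock molybdenum alkylidene Mo(=CHCMe2Ph)(=N-2,6-i-Pr2C6H3)[OCMe(CF3)2]2 (benzene, 50 °C). That catalyst type is established for enol ethers and for tetrasubstituted alkenes, and the closure returns 27.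

2. Step 6. The lactol reacts only through a small share of open hydroxy-aldehyde, so the homologation is slow and C1 (α to the aldehyde) may epimerise in K2CO3/MeOH, eroding the trans C1/C10 relationship. The fallback sets out from 10 and comes back at 13. A Wittig bromomethylenation with the ylide pre-formed from (bromomethyl)triphenylphosphonium bromide and KOt-Bu (THF, −78 °C) consumes the aldehyde form quickly and should give the bromoalkenol F2 (E/Z mixture). Treatment of F2 with LiN(i-Pr)2 (3.2 equiv, THF, −78 → 0 °C) dehydrobrominates it to the dianion 12, which is methylated in the same flask with iodomethane to give 13.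

3. Step 12. The organometallic reagent may deprotonate C7 (allylic and α to the ester) instead of adding, which would return epimerised or conjugated (ethylidene) ester, and the metal aldolate may undergo retro-aldol cleavage once the ketone stage is reached. The fallback sets out from 20 and comes back at 22. Transamination of the imide with Me(MeO)NH·HCl and AlMe3 (CH2Cl2, −20 → 0 °C) should give the Weinreb amide F3. MeMgBr (THF, −78 → 0 °C) then stops cleanly at the β-hydroxy methyl ketone F4 through the stable chelated adduct. A single addition of MeLi/CeCl3 at −78 °C to F4 gives the ketal diol 22, which is hydrolysed to 23 as in the main route.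

**Further compounds**

F1 | step 15 | tert-butyl-dimethylsilyl enol ether of the ring B-closed triene: cycloheptene (C5=C6) fused to the tetramethyl-1,3-dioxane, prop-1-en-2-yl on C5, 2-(silyloxy)allyl on C1, (1R,7S,8R,10S) | C=C(C)C1=C[C@@H]2C(C)(C)OC(C)(C)O[C@@H]2C[C@H](C)[C@H]1CC(=C)O[Si](C)(C)C(C)(C)C
F2 | step 6 | (3S,4R)-6-bromo-3-methyl-4-[(2-methyl-1,3-dioxolan-2-yl)methyl]hex-5-en-1-ol (E/Z mixture) | OCC[C@H](C)[C@@H](CC1(C)OCCO1)C=CBr
F3 | step 12 | (2S,3R,5S,6R)-2-ethenyl-3-hydroxy-N-methoxy-N,5-dimethyl-6-[(2-methyl-1,3-dioxolan-2-yl)methyl]non-7-ynamide | CON(C)C(=O)[C@@H](C=C)[C@H](O)C[C@H](C)[C@@H](CC1(C)OCCO1)C#CC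
F4 | step 12 | (3S,4R,6S,7R)-3-ethenyl-4-hydroxy-6-methyl-7-[(2-methyl-1,3-dioxolan-2-yl)methyl]dec-8-yn-2-one | CC(=O)[C@@H](C=C)[C@H](O)C[C@H](C)[C@@H](CC1(C)OCCO1)C#CC
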